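## Structural features

The target 11 is a 1,4-naphthoquinone. Ring A is the quinone ring (C1–C4, C4a, C8a) with carbonyls at C1 and C4 and a methoxy group on C2; ring B is the fused benzene ring (C4a, C5–C8, C8a) with a methoxy group on C6. A 3,4-dimethoxyphenyl ring (ring C) is joined to C8 by a biaryl single bond, so it sits peri to the C1 carbonyl, the same carbonyl that is flanked by the C2 methoxy group. There is no stereocenter, and because ring C has no ortho substituent the biaryl axis is not a stereogenic element. The fragile part is the 2-methoxy-1,4-quinone, a vinylogous ester and Michael acceptor that would not tolerate strong bases, nucleophiles or reductants, so it should be made last; the aryl methyl ethers are robust. The real difficulty is regiochemical: ring B is unsymmetrical, the C2 oxygen must lie next to the carbonyl that is peri to the aryl group (not at C3), and C8a sits in a crowded position between C4a and the arylated C8. The key step exploits the 1,3-relationship of the oxygens on C2 and C4. With C3 between them they form a masked β-dicarbonyl unit, so the C2–C3 bond can be made by a Claisen condensation between an acetyl group on C4a (C4, C3) and an acetic ester on C8a (C1, C2), leaving C1 as the free α-position of a naphthalene-1,3-diol, ready for oxygenation.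

## Logic of the disconnections

**11 ⇒ 10.** Cut: the O–CH3 bond of the methoxy group on C2. Reason: this oxygen is part of a vinylogous ester, best formed last from the vinylogous acid. Gain: the base- and nucleophile-sensitive methoxyquinone is absent from all earlier intermediates. Demand: the methyl group must end on the C2 oxygen and not on the C4 oxygen, so the forward step has to equilibrate under acid towards the para-quinone.

**10 ⇒ 9.** Cut: the C1=O bond; C1 returns to an aromatic C–H. Reason: without the C1 oxygen, the remaining oxygens at C2 and C4 are 1,3-related, which is the pattern a carbonyl condensation can build. Gain: the oxidation level drops to a naphthalene-1,3-diol that air alone can re-oxidise. Demand: oxygen must enter at C1 (para to the C4 hydroxyl, peri to ring C) and not at C3, and 9 must not couple with itself.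

**9 ⇒ 8.** Cut: C2–C3 of ring A, reading the two enols as ketones. Reason: it is the bond of a β-diketone. Gain: ring A opens to a single benzene ring that carries an acetyl group (C4, C3) and a CH2CO2Me group (C1, C2) ortho to each other. Demand: the acetyl enolate must attack the ester, and faster than any intermolecular condensation.

**8 ⇒ 5 + 6 (through 7).** Cut: the aryl–CH2 bond C8a–C1. Reason: C8a becomes an aryl electrophile and the two-carbon unit a zinc enolate 7 made from commercial 6; an oxygen leaving group is chosen on C8a because the same oxygen, as a phenol, can direct the earlier substitution at C8. Gain: the acetate unit is bought. Demand: a palladium coupling at a carbon flanked on both sides, with a nucleophile mild enough to leave the methyl ketone alone.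

**5 ⇒ 4.** Cut: the O–S bond of the triflate. Reason: the leaving group is installed only when it is needed. Gain: 4 is a plain ortho-hydroxyacetophenone. Demand: sulfonylation of a hindered, hydrogen-bonded phenol without enolising the ketone.

**4 ⇒ 2 + 3.** Cut: the biaryl bond between C8 and ring C. Reason: it separates an aryl bromide from the commercial boronic acid 3. Gain: ring C and its two methoxy groups are bought. Demand: cross-coupling next to a free phenol.

**2 ⇒ 1.** Cut: the C8–Br bond. Reason: in 1 the position para to the hydroxyl is occupied by the methoxy group and one ortho position by the acetyl group, so C8 is the only position the hydroxyl can activate. Gain: 1 is commercial and already holds the acetyl group, the C8a oxygen and the C6 methoxy group in the right places. Demand: ring bromination, not α-bromination of the ketone.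

## Other disconnections considered

**Alternative 1:** Cut: the ring B bonds C4a–C5 and C6–C7, which divides ring B into the vinylquinone A1 (2-[1-(3,4-dimethoxyphenyl)ethenyl]-6-methoxy-1,4-benzoquinone) and the ketene acetal A2 (1,1-dimethoxyethene).
- Forward key step: the electron-poor diene C4a=C8a–C8=C7 of A1 would take up electron-rich A2 in an inverse-demand Diels–Alder reaction, probably stepwise (CH2 of A2 onto C4a, then the acetal carbon onto C7). Two proton shifts would convert the adduct into the dihydronaphthalenediol A3. Elimination of one acetal methoxy group across C5–C6 and oxidation of the hydroquinone would complete 11.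
- In its favour: two skeletal bonds and ring B in one step, the C6 oxygen delivered by the dienophile, all three ring A oxygens present from the start, and a convergent assembly.
- Against it here: A1 is not a stock compound and needs its own sequence (aryl–vinyl coupling on a protected bromohydroquinone, then oxidative unmasking). Quinones with a 1-arylvinyl group tend to dimerise or polymerise. The zwitterion from A1 and A2 can also close through the C4 oxygen to a dihydrobenzofuran, or by [2+2] addition. The site of attack (C4a, not C3) rests on a polarity argument, C3 being the donor-substituted end of an enol ether, and is not enforced by ring size.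
- Comparison: on structure this plan is the better one in two respects: no oxygen has to be introduced later at the peri-hindered C1, and the quinone oxidation level is reached without a separate oxygenation. On mechanism the chosen plan is the safer one, because its closure allows only one ring size and its reacting groups are placed by a commercial arene. On step economy the two are about equal once the preparation of A1 is counted.

**Alternative 2:** Cut: the C5=C6 bond of ring B, both carbons becoming carbonyl groups. C5 becomes an aldehyde on C4a and C6 the ester of a (Z)-3,3-diarylacrylate, in A4 (methyl (2Z)-3-(3,4-dimethoxyphenyl)-3-(2-formyl-3,5,6-trimethoxyphenyl)prop-2-enoate).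
- Forward key step: low-valent titanium from TiCl3 and zinc would couple aldehyde and ester reductively. Because the ester oxygen is retained, the new C5=C6 bond is an enol ether, which is the C6 methoxy group of the aromatic naphthalene A5 (8-(3,4-dimethoxyphenyl)-1,2,4,6-tetramethoxynaphthalene). Oxidative demethylation with (NH4)2Ce(NO3)6 would then have to convert ring A into the quinone of 11.
- In its favour: ring A arrives with all three oxygens in fixed positions, the C6 methoxy group is created by the ring closure itself, aromatisation drives the coupling, and A5 is a stable, fully protected compound that is easy to handle.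
- Against it here: ester–aldehyde coupling is the least dependable member of the carbonyl-coupling family, since the aldehyde can pinacolise or be reduced and the acrylate is itself reducible. A4 needs a pentasubstituted benzaldehyde and a trisubstituted alkene of defined geometry, with ring A cis to the ester. The last oxidation must discriminate between three electron-rich rings and between a 2-methoxy-1,4-quinone and a 4-methoxy-1,2-quinone.
- Comparison: on structure it is the equal or the better of the chosen plan, as the positions of the quinone oxygens are unambiguous and no oxygenation at C1 is needed. On handling of the cyclised intermediate it is better (A5 against the air-sensitive 9). On mechanism it is weaker, with two uncertain steps in a row at the end. On step economy it is worse, since A4 alone should cost about as many steps as the whole chosen route.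

**Alternative 3:** Cut: C1–C2 of ring A. C1 becomes an aldehyde on C8a, and C2–C3–C4 an (E)-3-methoxyprop-2-enoyl group on C4a, in A6 (2-(3,4-dimethoxyphenyl)-4-methoxy-6-[(2E)-3-methoxyprop-2-enoyl]benzaldehyde).
- Forward key step: photoexcited (Bu4N)4W10O32 would abstract the formyl hydrogen. The aroyl radical at C1 would add to C2, the methoxy-bearing β-carbon of the enone, in a 6-endo closure, and back-transfer of hydrogen to C3 would give the racemic dihydroquinone A7. Enolisation and mild oxidation would then give 11, which erases the C2 stereocenter.
- In its favour: a catalytic, redox-neutral ring closure without protecting groups. The C2 methoxy group is carried in, so no late methylation and no question of which oxygen is methylated. The bond to the hindered C1 side is made intramolecularly.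
- Against it here: a β-methoxy enone is a weak, donor-substituted radical acceptor. The 6-endo mode has to beat 5-exo attack at C3, which would give an oxygen-stabilised radical and a five-membered indanedione ring. The substrate offers many abstractable O–CH3 hydrogens. A7 can lose its C2 methoxy group by β-elimination under the conditions that enolise it. A6 has an aldehyde ortho to an enolisable acyl group and is awkward to prepare; from 5 it would need formylation and a formyl-Claisen/O-methylation sequence.
- Comparison: on structure it is the equal of the chosen plan (same biaryl core, same ring closed) and better in delivering the methyl ether ready-made. On mechanism it depends on an untested regiochemical preference, whereas the chosen closure cannot go astray in ring size. On step economy it is no shorter and probably one or two steps longer.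

Key step: step 5

Assumption: the C8–aryl axis of 11 rotates freely, so no stereochemical element needs control; the atom numbers C1–C8a are those of the naphthoquinone 11 and are used for its precursors as well.

## Route

Step 1
Reactants: 1 2'-hydroxy-5'-methoxyacetophenone [1-(2-hydroxy-5-methoxyphenyl)ethan-1-one]
Product: 2 1-(3-bromo-2-hydroxy-5-methoxyphenyl)ethan-1-one
Conditions: NBS (1.05 equiv), NH4OAc (10 mol%), MeCN, 0 °C to rt
Reagents that add atoms: N-bromosuccinimide, O=C1CCC(=O)N1Br
Why: Electrophilic aromatic bromination; the hydroxyl is the strongest donor, its para position is blocked by the methoxy group and the free ortho position (future C8) is meta to the deactivating acetyl group, so bromine should enter there. Mild buffered NBS avoids the acid-catalysed α-bromination of the methyl ketone.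

Step 2
Reactants: 2 1-(3-bromo-2-hydroxy-5-methoxyphenyl)ethan-1-one; 3 3,4-dimethoxyphenylboronic acid
Product: 4 1-[3-(3,4-dimethoxyphenyl)-2-hydroxy-5-methoxyphenyl]ethan-1-one
Conditions: 3 (1.2 equiv), Pd(PPh3)4 (3 mol%), K2CO3 (3 equiv), 1,4-dioxane/H2O 4:1, 90 °C
Reagents that add atoms: none
Why: Suzuki–Miyaura coupling; oxidative addition of the C–Br bond to zerovalent palladium, transmetalation from the boronate and reductive elimination form the C8–ring C bond. Ortho-bromophenols couple with the hydroxyl free under aqueous carbonate, so no protecting group is spent.

Step 3
Reactants: 4 1-[3-(3,4-dimethoxyphenyl)-2-hydroxy-5-methoxyphenyl]ethan-1-one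
Product: 5 2-acetyl-6-(3,4-dimethoxyphenyl)-4-methoxyphenyl trifluoromethanesulfonate
Conditions: Tf2O (1.3 equiv), pyridine (3 equiv), CH2Cl2, 0 °C to rt
Reagents that add atoms: trifluoromethanesulfonic anhydride, O=S(=O)(OS(=O)(=O)C(F)(F)F)C(F)(F)F
Why: O-Sulfonylation of a phenol; Tf2O is reactive enough for a flanked, hydrogen-bonded hydroxyl, and pyridine at 0 °C does not enolise the methyl ketone. The C8a–O bond becomes a leaving group for palladium.

Step 4
Reactants: 5 2-acetyl-6-(3,4-dimethoxyphenyl)-4-methoxyphenyl trifluoromethanesulfonate; 6 methyl bromoacetate
Product: 8 methyl 2-[2-acetyl-6-(3,4-dimethoxyphenyl)-4-methoxyphenyl]acetate, via bromo(2-methoxy-2-oxoethyl)zinc 7 (not isolated)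
Conditions: 6 (2 equiv), Zn dust (TMSCl-activated), THF, 40 °C; then 5, Pd2(dba)3 (2.5 mol%), XPhos (10 mol%), THF, 65 °C
Reagents that add atoms: none
Why: Negishi-type α-arylation of a Reformatsky reagent; zinc inserts into the C–Br bond of 6, the aryl triflate adds oxidatively to zerovalent palladium (helped by the ortho acetyl group and made feasible at the doubly flanked carbon by the bulky biarylphosphine), and transmetalation and reductive elimination form the C8a–C1 bond. The weakly basic zinc enolate should neither enolise nor rapidly add to the hindered methyl ketone, and the methyl ester matches the methoxide of step 5.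

Step 5
Reactants: 8 methyl 2-[2-acetyl-6-(3,4-dimethoxyphenyl)-4-methoxyphenyl]acetate
Product: 10 8-(3,4-dimethoxyphenyl)-2-hydroxy-6-methoxynaphthalene-1,4-dione, via 5-(3,4-dimethoxyphenyl)-7-methoxynaphthalene-1,3-diol 9 (not isolated)
Conditions: NaOMe (3 equiv), MeOH, 65 °C, argon; then O2 (1 atm), rt; 1 M HCl work-up
Reagents that add atoms: dioxygen, O=O
Why: Intramolecular Claisen (Dieckmann-type) condensation followed by base-mediated autoxidation, the established way from 2-acylphenylacetates to naphthalene-1,3-diols and on to 2-hydroxy-1,4-naphthoquinones. Methoxide forms both enolates of 8 reversibly; the acetyl enolate (C3) attacks the ester carbonyl (C2), methoxide leaves, and the cyclic β-diketone enolises to the aromatic diol 9, held as its phenolate, which makes the sequence irreversible. Ring A closes in a 6-(enolendo)-exo-trig mode. The selectivity needed is C3 onto C2 and no other pairing: the benzylic ester enolate could reach the ketone only through a four-membered ring and is simply reprotonated in methanol, so it does not block the ester, and the six-membered closure should outrun intermolecular condensation. Once oxygen is admitted, the electron-rich phenolate of 9 gives up an electron, dioxygen is taken up at C1, the free α-position para to the C4 oxygen, and the hydroperoxide collapses to the C1 carbonyl of 10. C3 is activated too, but only attack at C1 leads directly to the para-quinone; dioxygen is small enough for the position peri to ring C, and the same crowding should disfavour coupling of two radicals through C1. No stereocenter is formed. Acidification releases 10 from its sodium salt.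

Step 6
Reactants: 10 8-(3,4-dimethoxyphenyl)-2-hydroxy-6-methoxynaphthalene-1,4-dione
Product: 11 8-(3,4-dimethoxyphenyl)-2,6-dimethoxynaphthalene-1,4-dione
Conditions: MeOH, conc. HCl (cat.), 65 °C
Reagents that add atoms: methanol, CO
Why: Acid-catalysed vinylogous Fischer esterification; 10 is a vinylogous carboxylic acid, methanol adds at C2 of the protonated quinone and water is lost. The reaction is under thermodynamic control, so any ether formed at the C4 oxygen (the ortho-quinone isomer) should revert and funnel to the more stable 2-methoxy-1,4-quinone; the aryl methyl ethers are inert to dilute methanolic HCl.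

## Compound list

1 | 2'-hydroxy-5'-methoxyacetophenone [1-(2-hydroxy-5-methoxyphenyl)ethan-1-one] | CC(=O)c1cc(OC)ccc1O | starting material
2 | 1-(3-bromo-2-hydroxy-5-methoxyphenyl)ethan-1-one | CC(=O)c1cc(OC)cc(Br)c1O | intermediate
3 | 3,4-dimethoxyphenylboronic acid | COc1ccc(B(O)O)cc1OC | starting material
4 | 1-[3-(3,4-dimethoxyphenyl)-2-hydroxy-5-methoxyphenyl]ethan-1-one | CC(=O)c1cc(OC)cc(-c2ccc(OC)c(OC)c2)c1O | intermediate
5 | 2-acetyl-6-(3,4-dimethoxyphenyl)-4-methoxyphenyl trifluoromethanesulfonate | CC(=O)c1cc(OC)cc(-c2ccc(OC)c(OC)c2)c1OS(=O)(=O)C(F)(F)F | intermediate
6 | methyl bromoacetate | BrCC(=O)OC | starting material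
7 | bromo(2-methoxy-2-oxoethyl)zinc (Reformatsky reagent, not isolated) | COC(=O)C[Zn]Br | intermediate
8 | methyl 2-[2-acetyl-6-(3,4-dimethoxyphenyl)-4-methoxyphenyl]acetate | COC(=O)Cc1c(C(C)=O)cc(OC)cc1-c1ccc(OC)c(OC)c1 | intermediate
9 | 5-(3,4-dimethoxyphenyl)-7-methoxynaphthalene-1,3-diol (not isolated) | Oc1cc(O)c2cc(OC)cc(-c3ccc(OC)c(OC)c3)c2c1 | intermediate
10 | 8-(3,4-dimethoxyphenyl)-2-hydroxy-6-methoxynaphthalene-1,4-dione | OC1=CC(=O)c2cc(OC)cc(-c3ccc(OC)c(OC)c3)c2C1=O | intermediate
11 | 8-(3,4-dimethoxyphenyl)-2,6-dimethoxynaphthalene-1,4-dione | COC1=CC(=O)c2cc(OC)cc(-c3ccc(OC)c(OC)c3)c2C1=O | target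

## Step count and least certain steps

Total step count: 6. Longest linear sequence: 6 steps (1 to 11); 3 and 6 enter as commercial side inputs.

**Step 4.** What may go wrong: slow oxidative addition and transmetalation at the doubly flanked C8a–O bond. That would give the zinc enolate 7 time to add to the acetyl group (Reformatsky addition), to condense with itself, or to attack the sulfur of the triflate and return 4. The fallback sets out from 5 and comes back at 8; it replaces the enolate by an allyl group and oxidises afterwards. 5 would be coupled with allylboronic acid pinacol ester (Pd(PPh3)4, CsF, THF, 65 °C) to give 1-[3-(3,4-dimethoxyphenyl)-5-methoxy-2-(prop-2-en-1-yl)phenyl]ethan-1-one F1. Lemieux–von Rudloff cleavage of the terminal alkene (KMnO4 cat., NaIO4, K2CO3, t-BuOH/H2O, rt) should give 2-[2-acetyl-6-(3,4-dimethoxyphenyl)-4-methoxyphenyl]acetic acid F2 without an aldehyde stage that could close by aldol reaction onto the neighbouring acetyl group. Esterification (MeI, KHCO3, DMF, rt) then returns to 8.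

**Step 5 (key step).** What may go wrong: the ring closure has little room for error, but the oxygenation stage may suffer from coupling of the naphthoxyl radical with itself through C3, from sluggish oxygen uptake at the peri-hindered C1, or from oxidative degradation of 10 in the alkaline medium. The fallback sets out from 8 and comes back at 11; it separates closure from oxidation and methylates before oxidising. The Claisen step would be run as above but quenched with degassed acid under argon and 9 isolated. Methanolic HCl at rt should etherify only the β-hydroxyl on C2 (through its keto tautomer) to give 5-(3,4-dimethoxyphenyl)-3,7-dimethoxynaphthalen-1-ol F3. Teuber oxidation of this single naphthol with ON(SO3K)2 (KH2PO4, acetone/H2O, rt), which converts a phenol with a free para position into the para-quinone, would then give 11 directly, bypassing 10 and step 6 at the cost of one extra step.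

**Step 6.** What may go wrong: incomplete conversion, because the etherification is an equilibrium that the water formed pushes back, or persistence of the ortho-quinone ether from methylation at the C4 oxygen. The fallback sets out from 10 and comes back at 11; it turns C2 into a leaving-group position instead of relying on equilibrium. SOCl2 (neat, 75 °C) would convert the vinylogous acid into the vinylogous acid chloride 2-chloro-8-(3,4-dimethoxyphenyl)-6-methoxynaphthalene-1,4-dione F4. NaOMe (1 equiv) in MeOH at 0 °C would then replace chloride at C2 by addition–elimination to give 11.

**Step 2.** What may go wrong: slow oxidative addition at the electron-rich ring once the phenol is deprotonated, with protodeboronation of the electron-rich boronic acid 3 taking over. The fallback sets out from 2 and comes back at 5; it changes the order so that no phenoxide is present during the coupling. 2 would be sulfonylated first (Tf2O, pyridine, CH2Cl2, 0 °C) to 2-acetyl-6-bromo-4-methoxyphenyl trifluoromethanesulfonate F5. 3 would then be coupled chemoselectively at the C–Br bond (Pd(PPh3)4, K3PO4, 1,4-dioxane, 80 °C), relying on the usual preference of this catalyst for C–Br over C–OTf in Suzuki–Miyaura reactions. This gives 5 with the same number of steps.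

## Further compounds

F1 | step 4 | 1-[3-(3,4-dimethoxyphenyl)-5-methoxy-2-(prop-2-en-1-yl)phenyl]ethan-1-one | C=CCc1c(C(C)=O)cc(OC)cc1-c1ccc(OC)c(OC)c1
F2 | step 4 | 2-[2-acetyl-6-(3,4-dimethoxyphenyl)-4-methoxyphenyl]acetic acid | OC(=O)Cc1c(C(C)=O)cc(OC)cc1-c1ccc(OC)c(OC)c1
F3 | step 5 | 5-(3,4-dimethoxyphenyl)-3,7-dimethoxynaphthalen-1-ol | COc1cc(O)c2cc(OC)cc(-c3ccc(OC)c(OC)c3)c2c1
F4 | step 6 | 2-chloro-8-(3,4-dimethoxyphenyl)-6-methoxynaphthalene-1,4-dione | ClC1=CC(=O)c2cc(OC)cc(-c3ccc(OC)c(OC)c3)c2C1=O
F5 | step 2 | 2-acetyl-6-bromo-4-methoxyphenyl trifluoromethanesulfonate | CC(=O)c1cc(OC)cc(Br)c1OS(=O)(=O)C(F)(F)F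
A1 | alternative 1 | 2-[1-(3,4-dimethoxyphenyl)ethenyl]-6-methoxycyclohexa-2,5-diene-1,4-dione | COC1=CC(=O)C=C(C(=C)c2ccc(OC)c(OC)c2)C1=O
A2 | alternative 1 | 1,1-dimethoxyethene | C=C(OC)OC
A3 | alternative 1 | 8-(3,4-dimethoxyphenyl)-2,6,6-trimethoxy-5,6-dihydronaphthalene-1,4-diol | COc1cc(O)c2c(c1O)C(c1ccc(OC)c(OC)c1)=CC(OC)(OC)C2
A4 | alternative 2 | methyl (2Z)-3-(3,4-dimethoxyphenyl)-3-(2-formyl-3,5,6-trimethoxyphenyl)prop-2-enoate | COC(=O)/C=C(\c1c(C=O)c(OC)cc(OC)c1OC)c1ccc(OC)c(OC)c1
A5 | alternative 2 | 8-(3,4-dimethoxyphenyl)-1,2,4,6-tetramethoxynaphthalene | COc1cc(-c2ccc(OC)c(OC)c2)c2c(OC)c(OC)cc(OC)c2c1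
A6 | alternative 3 | 2-(3,4-dimethoxyphenyl)-4-methoxy-6-[(2E)-3-methoxyprop-2-enoyl]benzaldehyde | CO/C=C/C(=O)c1cc(OC)cc(-c2ccc(OC)c(OC)c2)c1C=O
A7 | alternative 3 | racemic 8-(3,4-dimethoxyphenyl)-2,6-dimethoxy-2,3-dihydronaphthalene-1,4-dione (the 2S enantiomer is drawn) | CO[C@H]1CC(=O)c2cc(OC)cc(-c3ccc(OC)c(OC)c3)c2C1=O
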